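**Retrosynthetic overview**
- C3–Cl last: electrophilic chlorination of 2,4,7-tribromoindole, whose C2–Br comes from deoxybromination of 4,7-dibromooxindole.
- 4,7-Dibromooxindole comes from its 3-methylsulfanyl derivative by reductive C–S cleavage.
- Key C3–C3a disconnection: 2,5-dibromoaniline plus ethyl (methylsulfanyl)acetate. N-chlorination makes the aniline an ortho-carbon electrophile (nitrenium equivalent), and an azasulfonium ylide [2,3]-shift joins the aniline ortho carbon to the ester α-carbon, two carbons that are both nucleophilic in their native forms.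
- Ring order: the benzene ring is bought with both bromines in place; the five-membered ring closes by N1–C2 lactamisation directly after the C–C bond is made.

Assumption: the target has no stereocentre or stereogenic double bond, so it is a single achiral compound and needs no stereocontrol; the racemic C3 centre of 6, 7 and 8 is erased in step 2.

**Step 1**
Reactants: 1 2,5-dibromoaniline; 2 ethyl (methylsulfanyl)acetate
Product: 8 rac-4,7-dibromo-3-(methylsulfanyl)indolin-2-one, via N-chloro-2,5-dibromoaniline 3 (not isolated), via azasulfonium chloride 4 (not isolated), via sulfonium ylide 5 (not isolated), via cyclohexadienimine 6 (not isolated), via amino ester 7 (not isolated)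
Conditions: t-BuOCl, CH2Cl2, −65 °C; 2, −65 °C; Et3N, −65 °C → rt; then 2 M HCl, Et2O, rt → 40 °C
Reagents that add atoms: none
Why: Gassman oxindole synthesis, in which N-chlorination makes the aniline an N-electrophile, sulfide 2 displaces chloride to give 4, Et3N forms the ester-stabilised ylide 5, and its Sommelet–Hauser-type [2,3]-sigmatropic shift (possible only to C6, the one free ortho position, and favoured for electron-poor N-chloroanilines) joins the ester α-carbon to the aniline ortho carbon to give 6, which rearomatises to 7 and lactamises under acid; the C3 stereocentre forms as a racemate and is removed in step 2.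

**Step 2**
Reactants: 8 rac-4,7-dibromo-3-(methylsulfanyl)indolin-2-one
Product: 9 4,7-dibromoindolin-2-one
Conditions: Zn dust, AcOH, 70 °C
Reagents that add atoms: none
Why: Dissolving-metal reductive desulfurisation, in which zinc puts two electrons into the benzylic C–S bond α to the lactam carbonyl (giving the stabilised oxindole enolate and methanethiolate, both protonated by AcOH) while aryl C–Br bonds are inert to Zn/AcOH; no stereocentre remains.

**Step 3**
Reactants: 9 4,7-dibromoindolin-2-one
Product: 11 2,4,7-tribromo-1H-indole, via indol-2-yl phosphorodibromidate 10 (not isolated)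
Conditions: POBr3, imidazole, ClCH2CH2Cl, 80 °C
Reagents that add atoms: phosphorus oxybromide (phosphoryl tribromide), O=P(Br)(Br)Br
Why: Dehydrative bromination of a lactam (Vilsmeier–Haack-type activation), in which POBr3 O-phosphorylates the lactim tautomer to give 10, bromide adds at C2 and expels dibromophosphate, and tautomerisation gives the aromatic 2-bromoindole, with imidazole buffering HBr so the acid-sensitive product does not oligomerise; no stereocentre is involved.

**Step 4**
Reactants: 11 2,4,7-tribromo-1H-indole
Product: 12 2,4,7-tribromo-3-chloro-1H-indole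
Conditions: NCS, DMF, 0 °C → rt
Reagents that add atoms: N-chlorosuccinimide, O=C1CCC(=O)N1Cl
Why: Electrophilic aromatic substitution (SEAr) of the indole, in which C3 is the most nucleophilic position and the only unsubstituted pyrrole carbon, so chlorine enters there alone; the product is achiral.

**Compound list**
1 | 2,5-dibromoaniline | Nc1cc(Br)ccc1Br | starting material
2 | ethyl (methylsulfanyl)acetate | CCOC(=O)CSC | starting material
3 | N-chloro-2,5-dibromoaniline | ClNc1cc(Br)ccc1Br | intermediate
4 | [(2,5-dibromophenyl)amino](2-ethoxy-2-oxoethyl)methylsulfonium chloride (azasulfonium chloride) | CCOC(=O)C[S+](C)Nc1cc(Br)ccc1Br.[Cl-] | intermediate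
5 | azasulfonium ylide of 4 (carbanion α to ester and sulfur) | CCOC(=O)[CH-][S+](C)Nc1cc(Br)ccc1Br | intermediate
6 | ethyl 2-(2,5-dibromo-6-iminocyclohexa-2,4-dien-1-yl)-2-(methylsulfanyl)acetate (racemic, diastereomer mixture) | CCOC(=O)C(SC)C1C(Br)=CC=C(Br)C1=N | intermediate
7 | ethyl 2-(2-amino-3,6-dibromophenyl)-2-(methylsulfanyl)acetate (racemic) | CCOC(=O)C(SC)c1c(Br)ccc(Br)c1N | intermediate
8 | rac-4,7-dibromo-3-(methylsulfanyl)indolin-2-one | CSC1C(=O)Nc2c(Br)ccc(Br)c12 | intermediate
9 | 4,7-dibromoindolin-2-one (4,7-dibromooxindole) | O=C1Cc2c(Br)ccc(Br)c2N1 | intermediate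
10 | 4,7-dibromo-1H-indol-2-yl phosphorodibromidate | O=P(Br)(Br)Oc1cc2c(Br)ccc(Br)c2[nH]1 | intermediate
11 | 2,4,7-tribromo-1H-indole | Brc1cc2c(Br)ccc(Br)c2[nH]1 | intermediate
12 | 2,4,7-tribromo-3-chloro-1H-indole | Clc1c(Br)[nH]c2c(Br)ccc(Br)c12 | target

**Totals**
Total step count: 4. Longest linear sequence: 4 steps (1 → 8 → 9 → 11 → 12).

**Steps most likely to fail, with fallbacks**

Step 1 (most at risk). The aniline is doubly deactivated and the [2,3]-shift must enter the position next to bromine; ring chlorination of 3 is the competing path. Fallback, setting out from 1 and coming back at 9: build the same C3–C3a bond by the Sandmeyer isatin synthesis. Compound 1 with Cl3CCH(OH)2 and NH2OH·HCl (Na2SO4, aq. HCl, 90 °C) gives (2E)-N-(2,5-dibromophenyl)-2-(hydroxyimino)acetamide F1. Conc. H2SO4 at 80 °C cyclises it to 4,7-dibromoisatin F2. N2H4·H2O at 120 °C gives 4,7-dibromoisatin 3-hydrazone F3, which loses nitrogen on heating with NaOEt in EtOH (Wolff–Kishner) to give 9.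

Step 3. 2-Bromoindoles without a C3 substituent are acid-sensitive and the POBr3 reaction is often only moderate in yield. Fallback, setting out from 9 and coming back at 12: take the lactam to the indole level first and halogenate in the other order. Reduction of 9 with i-Bu2AlH (toluene, 0 °C → rt, acidic work-up for dehydration) gives 4,7-dibromo-1H-indole F5. NCS in DMF at 0 °C gives 4,7-dibromo-3-chloro-1H-indole F6. NBS in DMF at 0 °C → rt then brominates C2, the only pyrrole carbon left, to give 12.

Step 2. Zn/AcOH may cleave the α-amido C–S bond slowly, and forcing it risks C–Br reduction. Fallback, setting out from 8 and coming back at 9: make sulfur a leaving group before reduction. MeOTf in CH2Cl2 at 0 °C S-methylates 8 to (4,7-dibromo-2-oxoindolin-3-yl)dimethylsulfonium triflate F4. Its C–S bond is cleaved by Zn dust in AcOH at rt, with loss of dimethyl sulfide, to give 9.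

**Further compounds**
F1 | step 1 | (2E)-N-(2,5-dibromophenyl)-2-(hydroxyimino)acetamide | O=C(/C=N/O)Nc1cc(Br)ccc1Br
F2 | step 1 | 4,7-dibromo-1H-indole-2,3-dione (4,7-dibromoisatin) | O=C1Nc2c(Br)ccc(Br)c2C1=O
F3 | step 1 | (3Z)-4,7-dibromo-3-hydrazinylideneindolin-2-one | N/N=C1\C(=O)Nc2c(Br)ccc(Br)c21
F4 | step 2 | (4,7-dibromo-2-oxoindolin-3-yl)dimethylsulfonium trifluoromethanesulfonate (racemic) | C[S+](C)C1C(=O)Nc2c(Br)ccc(Br)c12.[O-]S(=O)(=O)C(F)(F)F
F5 | step 3 | 4,7-dibromo-1H-indole | Brc1ccc(Br)c2[nH]ccc12
F6 | step 3 | 4,7-dibromo-3-chloro-1H-indole | Clc1c[nH]c2c(Br)ccc(Br)c12
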